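If partner is treated as plentiful, c(substrate) falls as exp(−kt) with one constant k per temperature, and the share of substrate turned into target is one minus exp(−kt). That bench rule is tried here on four flasks, using three earlier runs.

| flask | substrate | partner | temperature | remark | time |
|---|---|---|---|---|---|
| Monday's | 0.061 M | 0.109 M | 45 °C | run made earlier |  |
| Thursday's | 0.14 M | 0.109 M | 80 °C | run made earlier |  |
| Wednesday's | 0.091 M | 0.16 M | 45 °C | run made earlier |  |
| summer | 0.091 M | 0.109 M | 50 °C |  | 12 h |
| noon | 0.091 M | 0.109 M | 80 °C |  | 12 h |
| winter | 0.091 M | 0.109 M |  | at 50 °C until 2.5 h, from then on at 110 °C | 12 h |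
| midnight | 0.091 M | 0.109 M | 110 °C |  | 12 h |

| run | time / h | target / % |
|---|---|---|
| Monday's | 0.500 | 6.2 |
| Monday's | 1.33 | 11.7 |
| Monday's | 2.50 | 22.7 |
| Monday's | 4.00 | 32.9 |
| Monday's | 6.00 | 43.7 |
| Monday's | 8.00 | 53.5 |
| Monday's | 10.0 | 60.9 |
| Thursday's | 0.200 | 35.5 |
| Thursday's | 0.333 | 46.9 |
| Thursday's | 0.417 | 52.6 |
| Thursday's | 0.500 | 58.5 |
| Thursday's | 0.833 | 69.3 |
| Thursday's | 1.33 | 75.3 |
| Thursday's | 2.50 | 77.2 |
| Wednesday's | 0.833 | 12.9 |
| Wednesday's | 1.33 | 17.3 |
| Wednesday's | 2.50 | 26.1 |
| Wednesday's | 5.00 | 45.4 |
| Wednesday's | 10.0 | 68.6 |

(each reading ± 1 percentage point)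

- the flask that comes out highest in amount of target, in percent of the substrate charged, or "all alike" when all lie within 1.5 percentage points (summer / noon / winter / midnight / all alike)
- target at the end, in percent of the substrate charged, summer
- target at the end, in percent of the substrate charged, noon
- target at the end, in percent of the substrate charged, winter
- target at the end, in percent of the substrate charged, midnight

- a reading or a percentage of target counts all its forms, free or not

Monday's last reading gives k = 0.0939 h⁻¹ at 45 °C. Over 12 h that constant turns 67.6 %, and summer, at 50 °C, is warmer than Monday's run, so this reckoning expects summer above that figure. Thursday's first reading gives k = 2.19 h⁻¹ at 80 °C, a half-life of 0.316 h, and noon, at the same temperature, has 38.0 such half-lives in its time.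

But the rule breaks on Thursday's run: at 2.50 h it says 99.6 %, more than the 77.2 % read there. That reading stands beside 77.9 %, the partner charged over the substrate charged in Thursday's run. This ratio marks the border. Call it the partner ceiling 120 %: partner charged over substrate charged, the percentage of the substrate that one partner per target can turn. This value, for the four flasks, lies above the whole substrate charge, so substrate is the limiting reagent there, and partner beyond one per substrate comes to 19.8 % of the substrate charged. This reckoning sets no partner limit below the whole substrate charge on the four flasks, and it does not rank them.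

The forecast does give numbers: noon highest, with summer 81 %, noon 94 %, winter 88 % and midnight 87 %. Its summer figure lies above the one reckoned here, and of 110 °C it says “the runs cannot exclude an adverse equilibrium or target loss”.

The flasks give summer 78.3 %, noon 96.8 %, winter 88.8 % and midnight 86.7 %, so noon stands highest, as forecast.

    substrate + partner → target, rate k1*[substrate]*[partner]^0.5 (k = 0.00890 M⁻⁰·⁵ min⁻¹, Ea = 84.0 kJ mol⁻¹)
    partner + target → over-reaction product (k = 0.00430 M⁻¹ min⁻¹, Ea = 78.0 kJ mol⁻¹)
    crystals ⇌ target, rate k3*(cs3 - [target]) while solid is left; crystals form when [target] > cs3 (solubility = 2.80 mM, k = 0.290 min⁻¹)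
    (constants at 50 °C)

Noon ends below its ceiling, with substrate at 0 %, partner at 13.8 % of its own charge and over-reaction product at 3.21 %. A neighbour like summer but charged with 0.044 M of partner has a ceiling of 48.4 %, which is below the figure reckoned for summer. That neighbour ends with partner, the first to run out there, at 0.549 % of its own charge, substrate at 52.0 %, and target at 47.8 %, below its ceiling of 48.4 %.

(Readings and results are calculated for an exercise.)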